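Heat looks like the cheap way to finish a slow coupling, but here it speeds the isomerisation more steeply than the coupling that makes the target, its activation energy lying 52.0 kJ/mol higher.

    second substrate + protic impurity → quenched substrate (k1 = 1.1 /M/s, Ea1 = 57.0 kJ/mol)
    starting material + second substrate → cross product (k2 = 0.37 /M/s, Ea2 = 41.0 kJ/mol)
    starting material + coupling partner → target (k3 = 0.18 /M/s, Ea3 = 36.0 kJ/mol)
    second substrate + coupling partner → second product (k4 = 0.99 /M/s, Ea4 = 52.0 kJ/mol)
    target ⇌ isomer of the product (K5 = 7.4, k5 = 0.0025 /s, Ea5 = 88.0 kJ/mol, ΔH5 = 60.0 kJ/mol)
    (constants at 25 °C)

in all of them: starting material 29 mM; coupling partner 31.9 mM; second substrate 14.5 mM; protic impurity 8.70 mM; time 10 min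

| charge | remark | temperature |
|---|---|---|
| north-west | at 25 °C until 3.0 min, from then on at 50 °C |  |
| south-west |  | 50 °C |
| east |  | 25 °C |

- at 25 °C the constants are as listed, elsewhere as the activation energies and enthalpies make them

1. the flask that comes out highest in amount of target, in percent of the starting material charged, or "all alike" when all lie within 1.5 percentage points (north-west / south-west / east / all alike)
2. target at the end, in percent of the starting material charged, north-west
3. target at the end, in percent of the starting material charged, south-west
4. target at the end, in percent of the starting material charged, east

Target and its isomer approach equilibrium with a relaxation half-life, both directions together, of 4.07 min at 25 °C and 0.290 min at 50 °C. Dividing the run by each gives 2.46 for east and 34.4 for south-west. This count of relaxation half-lives, run time over relaxation half-life, is the measure used here for kinetic against thermodynamic control in these flasks. The cold start in north-west offers little protection, since 24.1 half-lives, far more than one, still follow the warming. So this reckoning, with the hot count much larger than the cold one, puts east highest and the two warmed flasks low and close together. East should also keep target above its equilibrium share at 25 °C, 11.9 % of target plus isomer. The count gives this ranking, not the hot levels.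

The forecast named east, with 2 % for north-west, 1.8 % for south-west and 25.5 % for east, holding that hot “target relaxes within about 25 s to a quasi-steady level”.

The simulation puts east highest at 25.2 %, with 2.01 % in north-west and 1.85 % in south-west. Target in east is 40.8 % of target plus isomer, above the equilibrium share at 25 °C. In north-west target stood at 29.9 % at 3.00 min, the moment of warming, and at 4.37 % by 5.00 min, some 6.89 half-lives later, while the isomer rose from 9.17 % to 56.0 %. The method is one division, made for each temperature before a flask is charged.

Raising the second substrate to 58 mM in the south-west recipe leaves the temperature as it was. The isomerisation involves no other species, so the half-life and the count of 34.4 stay, and target should again be a small share of target plus isomer. That neighbour ends with cross product holding the most starting material, at 69.4 %, and with a smaller pool than south-west: isomer 9.18 %, target 0.195 %. Target's share there is 2.08 %, against 2.46 % in south-west.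

The constants used here are made up; the result is computed.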